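**Retrosynthetic overview**
1. Target 31 ⇐ desilylation of penta-TBS macrolide 30 ⇐ ring expansion of the C1–C3 cis-β-lactone of seco-alcohol 27 by intramolecular acyl transfer to O27 (4- → 28-membered ring, C1–O27 bond).
2. 27 ⇐ Stille coupling (C19–C20) of dienyl bromide 21 with trienylstannane 26.
3. 21 ⇐ syn-aldol (C14–C15) of ethyl ketone 14 with bromodienal 16, then 1,3-anti reduction (C13); the β-lactone of 14 ⇐ catalytic asymmetric ketene–aldehyde cyclocondensation (C2–C3) of aldehyde 11 with butanoyl chloride.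
4. 11 ⇐ C2-symmetric diol 4 (double allylation of pentane-1,5-diol), desymmetrised by mono cross-metathesis with ethyl vinyl ketone (C11=C12) and boronate oxa-Michael addition (C11–O).
5. 26 ⇐ (2R,3R)-2,3-dimethyloxirane + vinyl cuprate (C25–C26), diene cross-metathesis (C24=C25), stannyl-olefination (C20=C21). Ring order: β-lactone first (step 6), 28-membered lactone last (step 15).

Assumption: 15, 22 and the named catalysts/reagents are bought or made by their published preparations; TBS = tert-butyldimethylsilyl, TBSO = TBS-oxy, BDI = N,N'-bis(2,6-diisopropylphenyl)pentane-2,4-diiminate; C-numbers in the explanations are those of the target (C1 = lactone carbonyl, C27 = lactone carbinol); the ligand/reagent antipodes in steps 1, 6 and 8 are assigned from the published selectivity models and should be confirmed on the first batch.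

**Step 1**
Reactants: 1 pentane-1,5-diol; 2 allyl acetate
Product: 4 (4S,8S)-undeca-1,10-diene-4,8-diol, via mono-allylated diol 3 (not isolated)
Conditions: [Ir(cod)Cl]2 (5 mol%), (R)-Cl,MeO-BIPHEP (10 mol%), 4-Cl-3-NO2-C6H3CO2H (20 mol%), Cs2CO3 (40 mol%), 2 (10 equiv), dioxane, 90 °C
Reagents that add atoms: none
Why: Krische iridium-catalysed transfer-hydrogenative double C-allylation of a 1,n-diol sets C5 and C9 under catalyst control, and the minor enantiomer of the mono-adduct ends up in the separable meso diastereomer.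

**Step 2**
Reactants: 4 (4S,8S)-undeca-1,10-diene-4,8-diol; 5 pent-1-en-3-one
Product: 6 (4E,7S,11S)-7,11-dihydroxytetradeca-4,13-dien-3-one
Conditions: Hoveyda–Grubbs II (3 mol%), 5 (0.7 equiv, slow addition), CH2Cl2, 40 °C; recovered 4 recycled
Reagents that add atoms: none
Why: Olefin cross-metathesis of a terminal alkene with an enone gives the E-enone, and using the enone as limiting partner converts only one of the two equivalent termini (statistical desymmetrisation).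

**Step 3**
Reactants: 6 (4E,7S,11S)-7,11-dihydroxytetradeca-4,13-dien-3-one
Product: 8 (5S,7S,11S)-5,7,11-trihydroxytetradec-13-en-3-one, via cyclic phenylboronate 7 (not isolated)
Conditions: PhB(OH)2 (2.5 equiv), quinine-derived amine–thiourea (20 mol%), 4 Å MS, toluene, rt; then 30% H2O2, aq Na2CO3, 0 °C
Reagents that add atoms: phenylboronic acid, OB(O)c1ccccc1
Why: Falck-type boronic-acid-hemiester oxa-Michael addition delivers the B–OH oxygen from the C9 boronate to C11 through a chair six-membered boronate with both substituents equatorial, which sets the 9,11-syn diol (11S); the C5 hydroxyl has no acceptor in reach.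

**Step 4**
Reactants: 8 (5S,7S,11S)-5,7,11-trihydroxytetradec-13-en-3-one
Product: 9 (5S,7S,11S)-5,7,11-tris(TBSO)tetradec-13-en-3-one
Conditions: TBSOTf (3.6 equiv), 2,6-lutidine (6 equiv), CH2Cl2, −78 °C
Reagents that add atoms: tert-butyldimethylsilyl triflate, CC(C)(C)[Si](C)(C)OS(=O)(=O)C(F)(F)F
Why: Silyl-triflate silylation of the three secondary alcohols is much faster than ketone enol-silylation at −78 °C and gives fluoride-labile protection throughout.

**Step 5**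
Reactants: 9 (5S,7S,11S)-5,7,11-tris(TBSO)tetradec-13-en-3-one
Product: 11 (3S,7S,9S)-3,7,9-tris(TBSO)-11-oxotridecanal, via ozonide 10 (not isolated)
Conditions: O3, CH2Cl2, −78 °C; then PPh3, −78 °C → rt
Reagents that add atoms: ozone, [O-][O+]=O
Why: Ozonolysis with reductive work-up cleaves the only C=C in the molecule to the C3 aldehyde before any polyene is present.

**Step 6**
Reactants: 11 (3S,7S,9S)-3,7,9-tris(TBSO)-11-oxotridecanal; 12 butanoyl chloride
Product: 14 (3S,4R)-3-ethyl-4-[(2S,6S,8S)-2,6,8-tris(TBSO)-10-oxododecyl]oxetan-2-one, via ethylketene 13 (not isolated)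
Conditions: 12 (2.5 equiv, slow addition), O-TMS-quinidine (15 mol%), LiI (3 equiv), iPr2NEt (3 equiv), CH2Cl2/Et2O, −78 °C
Reagents that add atoms: none
Why: Nelson-type cinchona/Li-catalysed acyl halide–aldehyde cyclocondensation (stepwise ammonium-enolate aldol then lactonisation) gives the cis-β-lactone, with the alkaloid setting C2 (S) and C3 (R) and overriding the weak bias of the C5 silyl ether; the ketone is inert.

**Step 7**
Reactants: 15 glutaconaldehyde potassium salt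
Product: 16 (2E,4E)-5-bromopenta-2,4-dienal
Conditions: Ph3PBr2 (1.1 equiv), CH2Cl2, 0 °C → rt; then I2 (cat.), CH2Cl2, rt
Reagents that add atoms: dibromotriphenylphosphorane, BrP(Br)(c1ccccc1)(c1ccccc1)c1ccccc1
Why: O-phosphonium activation of the dienolate followed by addition–elimination of bromide (vinylogous acid to vinylogous acid bromide) gives the ω-bromodienal, and iodine equilibrates it to the E,E isomer.

**Step 8**
Reactants: 14 (3S,4R)-3-ethyl-4-[(2S,6S,8S)-2,6,8-tris(TBSO)-10-oxododecyl]oxetan-2-one; 16 (2E,4E)-5-bromopenta-2,4-dienal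
Product: 19 (3S,4R)-4-[(2S,6S,8S,11S,12R,13E,15E)-16-bromo-2,6,8-tris(TBSO)-12-hydroxy-11-methyl-10-oxohexadeca-13,15-dienyl]-3-ethyloxetan-2-one, via Z-enol borinate 17 (not isolated), via boron aldolate 18 (not isolated)
Conditions: (−)-Ipc2BOTf (1.6 equiv), iPr2NEt (2.2 equiv), CH2Cl2, −78 °C; 16 (1.5 equiv), −78 → −20 °C; pH 7 buffer/MeOH, 30% H2O2, 0 °C
Reagents that add atoms: none
Why: Paterson reagent-controlled syn-aldol: kinetic enolisation should favour the unhindered ethyl CH2 over the β-branched C12, the Z-enolate reacts through a Zimmerman–Traxler chair to give the 14,15-syn adduct, and the Ipc ligands select the aldehyde face (15R).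

**Step 9**
Reactants: 19 (the aldol adduct of step 8)
Product: 20 (3S,4R)-4-[(2S,6S,8R,10R,11R,12R,13E,15E)-16-bromo-2,6,8-tris(TBSO)-10,12-dihydroxy-11-methylhexadeca-13,15-dienyl]-3-ethyloxetan-2-one
Conditions: Me4NBH(OAc)3 (6 equiv), MeCN/AcOH (2:1), −30 °C
Reagents that add atoms: none
Why: Evans–Saksena reduction delivers hydride intramolecularly from the C15 alkoxy-borohydride through a chair transition state and gives the 13,15-anti diol (13R); the β-lactone and dienyl bromide are not reduced.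

**Step 10**
Reactants: 20 (the anti-diol of step 9)
Product: 21 (3S,4R)-4-[(2S,6S,8S,10R,11R,12R,13E,15E)-16-bromo-2,6,8,10,12-pentakis(TBSO)-11-methylhexadeca-13,15-dienyl]-3-ethyloxetan-2-one
Conditions: TBSOTf (3 equiv), 2,6-lutidine (5 equiv), CH2Cl2, −78 → 0 °C
Reagents that add atoms: tert-butyldimethylsilyl triflate, CC(C)(C)[Si](C)(C)OS(=O)(=O)C(F)(F)F
Why: Silylation of both carbinols leaves the incoming C27–OH as the only free hydroxyl at the ring-expansion stage.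

**Step 11**
Reactants: 22 (2R,3R)-2,3-dimethyloxirane
Product: 23 (2R,3R)-3-methylpent-4-en-2-ol
Conditions: CH2=CHMgBr (1.5 equiv), CuI (10 mol%), THF, −30 → 0 °C; aq NH4Cl
Reagents that add atoms: vinylmagnesium bromide, C=C[Mg]Br
Why: Copper-catalysed SN2 opening of the C2-symmetric trans-epoxide inverts the attacked carbon and gives the 26,27-syn stereodiad (26R,27R) from the chiral pool.

**Step 12**
Reactants: 23 (2R,3R)-3-methylpent-4-en-2-ol; 24 (2E,4E)-hexa-2,4-dienal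
Product: 25 (2E,4E,6R,7R)-7-hydroxy-6-methylocta-2,4-dienal
Conditions: 24 (4 equiv), Hoveyda–Grubbs II (5 mol%), CH2Cl2, 40 °C
Reagents that add atoms: none
Why: Chemoselective diene cross-metathesis: the ruthenium carbene engages the methyl-capped 4,5-olefin of the dienal while the electron-poor conjugated enal olefin is spared, giving the E,E-dienal and propene.

**Step 13**
Reactants: 25 (2E,4E,6R,7R)-7-hydroxy-6-methylocta-2,4-dienal
Product: 26 (2R,3R,4E,6E,8E)-3-methyl-9-(tributylstannyl)nona-4,6,8-trien-2-ol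
Conditions: Bu3SnCHI2 (2 equiv), CrCl2 (8 equiv), DMF/THF, rt, dark
Reagents that add atoms: tributyl(diiodomethyl)stannane, CCCC[Sn](CCCC)(CCCC)C(I)I
Why: Takai–Utimoto-type chromium(II) olefination with Hodgson's stannyl reagent (gem-dichromium addition then elimination) gives the E-alkenylstannane and tolerates the free alcohol.

**Step 14**
Reactants: 21 (the penta-TBS dienyl bromide of step 10); 26 (2R,3R,4E,6E,8E)-3-methyl-9-(tributylstannyl)nona-4,6,8-trien-2-ol
Product: 27 (3S,4R)-3-ethyl-4-[(2S,6S,8S,10R,11R,12R,13E,15E,17E,19E,21E,23R,24R)-24-hydroxy-11,23-dimethyl-2,6,8,10,12-pentakis(TBSO)pentacosa-13,15,17,19,21-pentaenyl]oxetan-2-one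
Conditions: Pd2(dba)3 (5 mol%), AsPh3 (40 mol%), NMP, 35 °C, dark
Reagents that add atoms: none
Why: Stille coupling joins C19 and C20 with retention of both olefin geometries under neutral conditions that spare the β-lactone and the free C27–OH.

**Step 15**
Reactants: 27 (the seco-alcohol β-lactone of step 14)
Product: 30 (3S,4R,6S,10S,12S,14R,15R,16R,17E,19E,21E,23E,25E,27R,28R)-3-ethyl-4-hydroxy-15,27,28-trimethyl-6,10,12,14,16-pentakis(TBSO)-1-oxacyclooctacosa-17,19,21,23,25-pentaen-2-one, via zinc C27-alkoxide 28 (not isolated), via zinc C3-alkoxide 29 (not isolated)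
Conditions: (BDI)ZnN(SiMe3)2 (15 mol%), toluene (0.5 mM, syringe-pump addition of 27), 25 → 40 °C, dark; then wet Et2O, silica
Reagents that add atoms: none
Why: Proposed new method: a zinc-alkoxide-catalysed ring-expanding translactonisation in which the β-lactone serves as a strain-activated acyl donor for its own remote hydroxyl — the C27–OH protonolyses the Zn–N bond to give alkoxide 28, zinc binds the β-lactone carbonyl and the alkoxide inserts into the acyl–O bond (the coordination–insertion step by which (BDI)Zn alkoxides polymerise β-butyrolactone with retention at the carbinol carbon), so the four-membered ring grows by the 24 tether atoms into the 28-membered lactone and releases O3 as zinc alkoxide 29, which is protonated by the C27–OH of the next substrate molecule to turn the catalyst over; roughly 20 kcal/mol of ring strain makes the step irreversible, high dilution favours cyclisation over oligomerisation, the unstrained α-branched product ester is not transesterified at this temperature, and C2/C3 are untouched (no alkyl–O cleavage, no enolisation); closest known reactions are β-lactone ring-opening polymerisation, β-lactam-to-macrolactam transamidative ring expansion and intramolecular β-lactone translactonisation to δ-lactones.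

**Step 16**
Reactants: 30 (the penta-TBS macrolide of step 15)
Product: 31 (3S,4R,6S,10S,12S,14R,15R,16R,17E,19E,21E,23E,25E,27R,28R)-3-ethyl-4,6,10,12,14,16-hexahydroxy-15,27,28-trimethyl-1-oxacyclooctacosa-17,19,21,23,25-pentaen-2-one
Conditions: HF·pyridine, pyridine, THF, 0 °C → rt, dark
Reagents that add atoms: none
Why: Buffered fluoride desilylation removes all five TBS ethers without ionising the C15 allylic alcohol next to the pentaene and without touching any stereocentre.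

**Compound list**
1 | pentane-1,5-diol | OCCCCCO | starting material
2 | allyl acetate | CC(=O)OCC=C | starting material
3 | (5S)-oct-7-ene-1,5-diol (mono-allylated diol; not isolated) | C=CC[C@@H](O)CCCCO | intermediate
4 | (4S,8S)-undeca-1,10-diene-4,8-diol | C=CC[C@@H](O)CCC[C@H](O)CC=C | intermediate
5 | pent-1-en-3-one (ethyl vinyl ketone) | C=CC(=O)CC | starting material
6 | (4E,7S,11S)-7,11-dihydroxytetradeca-4,13-dien-3-one | CCC(=O)/C=C/C[C@@H](O)CCC[C@H](O)CC=C | intermediate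
7 | cyclic phenylboronate (2-phenyl-1,3,2-dioxaborinane) of the 5,7-syn-diol of 8 (not isolated) | CCC(=O)C[C@@H]1C[C@H](CCC[C@H](O)CC=C)OB(c2ccccc2)O1 | intermediate
8 | (5S,7S,11S)-5,7,11-trihydroxytetradec-13-en-3-one | CCC(=O)C[C@@H](O)C[C@@H](O)CCC[C@H](O)CC=C | intermediate
9 | (5S,7S,11S)-5,7,11-tris(TBSO)tetradec-13-en-3-one | CCC(=O)C[C@@H](O[Si](C)(C)C(C)(C)C)C[C@@H](O[Si](C)(C)C(C)(C)C)CCC[C@H](O[Si](C)(C)C(C)(C)C)CC=C | intermediate
10 | ozonide (3-substituted 1,2,4-trioxolane, epimers at the acetal carbon) of 9 (not isolated) | CCC(=O)C[C@@H](O[Si](C)(C)C(C)(C)C)C[C@@H](O[Si](C)(C)C(C)(C)C)CCC[C@H](O[Si](C)(C)C(C)(C)C)CC1OCOO1 | intermediate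
11 | (3S,7S,9S)-3,7,9-tris(TBSO)-11-oxotridecanal | CCC(=O)C[C@@H](O[Si](C)(C)C(C)(C)C)C[C@@H](O[Si](C)(C)C(C)(C)C)CCC[C@H](O[Si](C)(C)C(C)(C)C)CC=O | intermediate
12 | butanoyl chloride | CCCC(Cl)=O | starting material
13 | ethylketene (but-1-en-1-one; not isolated) | CCC=C=O | intermediate
14 | (3S,4R)-3-ethyl-4-[(2S,6S,8S)-2,6,8-tris(TBSO)-10-oxododecyl]oxetan-2-one | CCC(=O)C[C@@H](O[Si](C)(C)C(C)(C)C)C[C@@H](O[Si](C)(C)C(C)(C)C)CCC[C@H](O[Si](C)(C)C(C)(C)C)C[C@H]1OC(=O)[C@H]1CC | intermediate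
15 | glutaconaldehyde potassium salt [potassium (1E,3E)-5-oxopenta-1,3-dien-1-olate] | [K+].[O-]/C=C/C=C/C=O | starting material
16 | (2E,4E)-5-bromopenta-2,4-dienal | O=C/C=C/C=C/Br | intermediate
17 | (Z)-enol diisopinocampheylborinate of 14 (C13–O–B, C13=C14; not isolated) | C/C=C(\OB([C@@H]1C[C@@H]2C[C@H]([C@H]1C)C2(C)C)[C@@H]1C[C@@H]2C[C@H]([C@H]1C)C2(C)C)C[C@@H](O[Si](C)(C)C(C)(C)C)C[C@@H](O[Si](C)(C)C(C)(C)C)CCC[C@H](O[Si](C)(C)C(C)(C)C)C[C@H]1OC(=O)[C@H]1CC | intermediate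
18 | diisopinocampheylboron aldolate of 19 (C15–O–B; not isolated) | Br/C=C/C=C/[C@@H](OB([C@@H]1C[C@@H]2C[C@H]([C@H]1C)C2(C)C)[C@@H]1C[C@@H]2C[C@H]([C@H]1C)C2(C)C)[C@H](C)C(=O)C[C@@H](O[Si](C)(C)C(C)(C)C)C[C@@H](O[Si](C)(C)C(C)(C)C)CCC[C@H](O[Si](C)(C)C(C)(C)C)C[C@H]1OC(=O)[C@H]1CC | intermediate
19 | (3S,4R)-4-[(2S,6S,8S,11S,12R,13E,15E)-16-bromo-2,6,8-tris(TBSO)-12-hydroxy-11-methyl-10-oxohexadeca-13,15-dienyl]-3-ethyloxetan-2-one | Br/C=C/C=C/[C@@H](O)[C@H](C)C(=O)C[C@@H](O[Si](C)(C)C(C)(C)C)C[C@@H](O[Si](C)(C)C(C)(C)C)CCC[C@H](O[Si](C)(C)C(C)(C)C)C[C@H]1OC(=O)[C@H]1CC | intermediate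
20 | (3S,4R)-4-[(2S,6S,8R,10R,11R,12R,13E,15E)-16-bromo-2,6,8-tris(TBSO)-10,12-dihydroxy-11-methylhexadeca-13,15-dienyl]-3-ethyloxetan-2-one | Br/C=C/C=C/[C@@H](O)[C@H](C)[C@H](O)C[C@@H](O[Si](C)(C)C(C)(C)C)C[C@@H](O[Si](C)(C)C(C)(C)C)CCC[C@H](O[Si](C)(C)C(C)(C)C)C[C@H]1OC(=O)[C@H]1CC | intermediate
21 | (3S,4R)-4-[(2S,6S,8S,10R,11R,12R,13E,15E)-16-bromo-2,6,8,10,12-pentakis(TBSO)-11-methylhexadeca-13,15-dienyl]-3-ethyloxetan-2-one | Br/C=C/C=C/[C@@H](O[Si](C)(C)C(C)(C)C)[C@H](C)[C@H](O[Si](C)(C)C(C)(C)C)C[C@@H](O[Si](C)(C)C(C)(C)C)C[C@@H](O[Si](C)(C)C(C)(C)C)CCC[C@H](O[Si](C)(C)C(C)(C)C)C[C@H]1OC(=O)[C@H]1CC | intermediate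
22 | (2R,3R)-2,3-dimethyloxirane (trans-2,3-epoxybutane) | C[C@H]1O[C@@H]1C | starting material
23 | (2R,3R)-3-methylpent-4-en-2-ol | O[C@H](C)[C@H](C)C=C | intermediate
24 | (2E,4E)-hexa-2,4-dienal | C/C=C/C=C/C=O | starting material
25 | (2E,4E,6R,7R)-7-hydroxy-6-methylocta-2,4-dienal | O[C@H](C)[C@H](C)/C=C/C=C/C=O | intermediate
26 | (2R,3R,4E,6E,8E)-3-methyl-9-(tributylstannyl)nona-4,6,8-trien-2-ol | O[C@H](C)[C@H](C)/C=C/C=C/C=C/[Sn](CCCC)(CCCC)CCCC | intermediate
27 | (3S,4R)-3-ethyl-4-[(2S,6S,8S,10R,11R,12R,13E,15E,17E,19E,21E,23R,24R)-24-hydroxy-11,23-dimethyl-2,6,8,10,12-pentakis(TBSO)pentacosa-13,15,17,19,21-pentaenyl]oxetan-2-one | O[C@H](C)[C@H](C)/C=C/C=C/C=C/C=C/C=C/[C@@H](O[Si](C)(C)C(C)(C)C)[C@H](C)[C@H](O[Si](C)(C)C(C)(C)C)C[C@@H](O[Si](C)(C)C(C)(C)C)C[C@@H](O[Si](C)(C)C(C)(C)C)CCC[C@H](O[Si](C)(C)C(C)(C)C)C[C@H]1OC(=O)[C@H]1CC | intermediate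
28 | (BDI)Zn C27-alkoxide of 27 (not isolated) | CC1=CC(C)=[N+](c2c(C(C)C)cccc2C(C)C)[Zn-](O[C@H](C)[C@H](C)/C=C/C=C/C=C/C=C/C=C/[C@@H](O[Si](C)(C)C(C)(C)C)[C@H](C)[C@H](O[Si](C)(C)C(C)(C)C)C[C@@H](O[Si](C)(C)C(C)(C)C)C[C@@H](O[Si](C)(C)C(C)(C)C)CCC[C@H](O[Si](C)(C)C(C)(C)C)C[C@H]2OC(=O)[C@H]2CC)N1c1c(C(C)C)cccc1C(C)C | intermediate
29 | (BDI)Zn C3-alkoxide of macrolide 30 (not isolated) | CC[C@@H]1C(=O)O[C@H](C)[C@H](C)/C=C/C=C/C=C/C=C/C=C/[C@@H](O[Si](C)(C)C(C)(C)C)[C@H](C)[C@H](O[Si](C)(C)C(C)(C)C)C[C@@H](O[Si](C)(C)C(C)(C)C)C[C@@H](O[Si](C)(C)C(C)(C)C)CCC[C@H](O[Si](C)(C)C(C)(C)C)C[C@H]1O[Zn-]2N(c3c(C(C)C)cccc3C(C)C)C(C)=CC(C)=[N+]2c2c(C(C)C)cccc2C(C)C | intermediate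
30 | (3S,4R,6S,10S,12S,14R,15R,16R,17E,19E,21E,23E,25E,27R,28R)-3-ethyl-4-hydroxy-15,27,28-trimethyl-6,10,12,14,16-pentakis(TBSO)-1-oxacyclooctacosa-17,19,21,23,25-pentaen-2-one | CC[C@@H]1C(=O)O[C@H](C)[C@H](C)/C=C/C=C/C=C/C=C/C=C/[C@@H](O[Si](C)(C)C(C)(C)C)[C@H](C)[C@H](O[Si](C)(C)C(C)(C)C)C[C@@H](O[Si](C)(C)C(C)(C)C)C[C@@H](O[Si](C)(C)C(C)(C)C)CCC[C@H](O[Si](C)(C)C(C)(C)C)C[C@H]1O | intermediate
31 | (3S,4R,6S,10S,12S,14R,15R,16R,17E,19E,21E,23E,25E,27R,28R)-3-ethyl-4,6,10,12,14,16-hexahydroxy-15,27,28-trimethyl-1-oxacyclooctacosa-17,19,21,23,25-pentaen-2-one (CNP0382847.1) | CC[C@@H]1C(=O)O[C@H](C)[C@H](C)/C=C/C=C/C=C/C=C/C=C/[C@@H](O)[C@H](C)[C@H](O)C[C@@H](O)C[C@@H](O)CCC[C@H](O)C[C@H]1O | target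

**Step count and risks**
Total step count: 16. Longest linear sequence: 12 steps (steps 1–6, 8–10, 14–16, from pentane-1,5-diol).

Most likely to fail, step 15 (the proposed ring expansion: oligomerisation, or a zinc alkoxide too hindered to insert). The fallback sets out from 27 and comes back at 30. LiOH in aqueous THF at 0 °C opens the β-lactone by acyl–O cleavage, with retention at C3, to the seco acid F1. Yamaguchi activation (2,4,6-trichlorobenzoyl chloride, Et3N) gives the mixed anhydride F2, and slow addition to DMAP in toluene at high dilution closes the 28-membered lactone 30. The free C3–OH can at worst re-close to β-lactone 27, which is recycled.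

Second, step 8 (ethyl-ketone aldol: enolisation may occur partly at C12, and reagent control of the aldehyde face may be only moderate). The fallback sets out from 4 and 16 and comes back at 21; it makes C11–C12 instead of C14–C15 through a methyl-ketone aldol whose enolisation regiochemistry is unambiguous.
- Diol 4 is bis-silylated (TBSOTf, 2,6-lutidine) to the diene F3 and doubly ozonolysed to the C2-symmetric dialdehyde F4. One aldehyde undergoes the step-6 cyclocondensation with 12 to give the β-lactone aldehyde F5 (statistical; F4 and bis-lactone are separated and recycled).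
- Bromodienal 16 undergoes an Evans syn-aldol with (S)-4-benzyl-3-propionyloxazolidin-2-one (Bu2BOTf, Et3N) to give the imide F6. Transamination (MeONHMe·HCl, AlMe3) gives the Weinreb amide F7, TBSOTf gives the silyl ether F8, and MeMgBr gives the methyl ketone F9.
- An Ipc2BCl/Et3N aldol of F9 (enolisation at the methyl group only) with F5 gives the 11-hydroxy-13-ketone F10. Me4NBH(OAc)3 then gives the 11,13-anti diol F11, and TBSOTf/2,6-lutidine gives 21.

Third, step 12 (diene cross-metathesis: the carbene may engage the wrong olefin of the dienal or give E/Z mixtures). The fallback sets out from 23 and comes back at 25. Cross-metathesis of 23 with crotonaldehyde (Hoveyda–Grubbs II) gives the simple enal F12, and a Wittig reaction with Ph3P=CHCHO (toluene, 80 °C) adds the second E-olefin to give 25.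

**Further compounds**
F1 | step 15 | seco acid: (2S,3R,5S,9S,11S,13R,14R,15R,16E,18E,20E,22E,24E,26R,27R)-2-ethyl-3,27-dihydroxy-14,26-dimethyl-5,9,11,13,15-pentakis(TBSO)octacosa-16,18,20,22,24-pentaenoic acid | O[C@H](C)[C@H](C)/C=C/C=C/C=C/C=C/C=C/[C@@H](O[Si](C)(C)C(C)(C)C)[C@H](C)[C@H](O[Si](C)(C)C(C)(C)C)C[C@@H](O[Si](C)(C)C(C)(C)C)C[C@@H](O[Si](C)(C)C(C)(C)C)CCC[C@H](O[Si](C)(C)C(C)(C)C)C[C@@H](O)[C@H](CC)C(=O)O
F2 | step 15 | mixed anhydride of F1 with 2,4,6-trichlorobenzoic acid | O[C@H](C)[C@H](C)/C=C/C=C/C=C/C=C/C=C/[C@@H](O[Si](C)(C)C(C)(C)C)[C@H](C)[C@H](O[Si](C)(C)C(C)(C)C)C[C@@H](O[Si](C)(C)C(C)(C)C)C[C@@H](O[Si](C)(C)C(C)(C)C)CCC[C@H](O[Si](C)(C)C(C)(C)C)C[C@@H](O)[C@H](CC)C(=O)OC(=O)c1c(Cl)cc(Cl)cc1Cl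
F3 | step 8 | (4S,8S)-4,8-bis(TBSO)undeca-1,10-diene | C=CC[C@@H](O[Si](C)(C)C(C)(C)C)CCC[C@H](O[Si](C)(C)C(C)(C)C)CC=C
F4 | step 8 | (3S,7S)-3,7-bis(TBSO)nonanedial | O=CC[C@@H](O[Si](C)(C)C(C)(C)C)CCC[C@H](O[Si](C)(C)C(C)(C)C)CC=O
F5 | step 8 | (3S,7S)-3,7-bis(TBSO)-8-[(2R,3S)-3-ethyl-4-oxooxetan-2-yl]octanal | O=CC[C@@H](O[Si](C)(C)C(C)(C)C)CCC[C@H](O[Si](C)(C)C(C)(C)C)C[C@H]1OC(=O)[C@H]1CC
F6 | step 8 | (4S)-4-benzyl-3-[(2S,3R,4E,6E)-7-bromo-3-hydroxy-2-methylhepta-4,6-dienoyl]oxazolidin-2-one | Br/C=C/C=C/[C@@H](O)[C@H](C)C(=O)N1C(=O)OC[C@@H]1Cc1ccccc1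
F7 | step 8 | (2S,3R,4E,6E)-7-bromo-3-hydroxy-N-methoxy-N,2-dimethylhepta-4,6-dienamide | Br/C=C/C=C/[C@@H](O)[C@H](C)C(=O)N(C)OC
F8 | step 8 | (2S,3R,4E,6E)-7-bromo-3-(TBSO)-N-methoxy-N,2-dimethylhepta-4,6-dienamide | Br/C=C/C=C/[C@@H](O[Si](C)(C)C(C)(C)C)[C@H](C)C(=O)N(C)OC
F9 | step 8 | (3S,4R,5E,7E)-8-bromo-4-(TBSO)-3-methylocta-5,7-dien-2-one | Br/C=C/C=C/[C@@H](O[Si](C)(C)C(C)(C)C)[C@H](C)C(C)=O
F10 | step 8 | 11-hydroxy-13-ketone (target numbering): C1–C3 cis-β-lactone; 5,9,15-tris(TBSO); 11S-OH; (16E,18E)-19-bromo | Br/C=C/C=C/[C@@H](O[Si](C)(C)C(C)(C)C)[C@H](C)C(=O)C[C@@H](O)C[C@@H](O[Si](C)(C)C(C)(C)C)CCC[C@H](O[Si](C)(C)C(C)(C)C)C[C@H]1OC(=O)[C@H]1CC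
F11 | step 8 | 11,13-anti diol (target numbering): C1–C3 cis-β-lactone; 5,9,15-tris(TBSO); 11-OH and 13-OH free; (16E,18E)-19-bromo | Br/C=C/C=C/[C@@H](O[Si](C)(C)C(C)(C)C)[C@H](C)[C@H](O)C[C@@H](O)C[C@@H](O[Si](C)(C)C(C)(C)C)CCC[C@H](O[Si](C)(C)C(C)(C)C)C[C@H]1OC(=O)[C@H]1CC
F12 | step 12 | (2E,4R,5R)-5-hydroxy-4-methylhex-2-enal | O[C@H](C)[C@H](C)/C=C/C=O
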